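## Retrosynthetic overview

1. Target ⇒ desilylation, then epoxide → allylic alcohol isomerisation that leaves C2''–O untouched ⇒ (2''R)-6-(epoxyprenyl)flavanone.
2. Key C–O disconnection, C2''–O: oxygen transfer anchored on the 5-OH, selective for the 6-prenyl group and for one alkene face of 7,4'-bis-silyl (2S)-6,8-diprenylnaringenin.
3. Second C–O disconnection, O1–C2: asymmetric oxa-Michael closure of the symmetric 3',5'-diprenyl-2',4',6'-trihydroxychalcone. Both ortho-OH groups are equivalent, so no 6/8 regiochemical problem arises.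
4. Chalcone ⇒ aldol condensation of 3,5-diprenylphloroacetophenone with 4-silyloxybenzaldehyde. The ketone ⇒ phloroacetophenone + 2 prenyl bromide.
5. Ring order: rings A and B are bought. Pyranone ring C is closed first (step 3). A transient oxirane follows (step 4) and is opened in step 5.

The facial sense of the chiral catalysts in steps 3 and 4 is assigned by test reactions. Both are available in both (pseudo)enantiomeric forms, and the form that gives 2S and 2''R is the one meant. TBS = tert-butyldimethylsilyl.

## Route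

**Step 1**
Reactants: 1 2,4,6-trihydroxyacetophenone; 2 prenyl bromide
Product: 3 3,5-diprenylphloroacetophenone
Conditions: 2 (2.1 equiv), KOH (2.2 equiv), H2O, 0 °C to rt
Reagents that add atoms: prenyl bromide (2), CC(C)=CCBr
Why: Base-mediated C-allylation of the ambident phloroglucinolate, where water favours C- over O-alkylation and the two free ring carbons are equivalent, so the 3,5-dialkylated ketone is the main aromatic product; no stereocentre is formed.

**Step 2**
Reactants: 3 3,5-diprenylphloroacetophenone; 4 4-(tert-butyldimethylsilyloxy)benzaldehyde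
Product: 6 (E)-4-O-TBS-2',4',6'-trihydroxy-3',5'-diprenylchalcone, via aldol adduct 5 (not isolated)
Conditions: LiHMDS (5 equiv), THF, −78 °C to rt; cold 1 M HCl quench
Reagents that add atoms: 4-(tert-butyldimethylsilyloxy)benzaldehyde (4), CC(C)(C)[Si](C)(C)Oc1ccc(C=O)cc1
Why: Claisen–Schmidt aldol condensation on the fully lithiated polyanion, in which excess LiHMDS masks the three OH groups as phenoxides and forms the methyl ketone enolate, which adds to 4 and loses hydroxide by E1cB to the E-enone; in strong aprotic base the chalcone stays open, and the fast cold acid quench keeps it open.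

**Step 3**
Reactants: 6 (E)-4-O-TBS-2',4',6'-trihydroxy-3',5'-diprenylchalcone
Product: 8 (2S)-7,4'-bis-O-TBS-6,8-diprenylnaringenin, via (2S)-4'-O-TBS-6,8-diprenylnaringenin 7 (not isolated)
Conditions: quinidine- or quinine-derived 3,5-(CF3)2C6H3-thiourea (10 mol %; pseudoenantiomer chosen for 2S), PhMe, −20 °C; then TBSCl (1.2 equiv), imidazole, DMF, 0 °C
Reagents that add atoms: tert-butyldimethylsilyl chloride, CC(C)(C)[Si](C)(C)Cl
Why: Organocatalytic asymmetric intramolecular oxa-Michael addition (biomimetic chalcone-to-flavanone closure), in which the quinuclidine activates an ortho-OH while the thiourea binds the carbonyl held s-cis by the other ortho-OH, so O1 adds to one enone face and sets 2S; immediate silylation of the acidic, non-chelated 7-OH (the chelated 5-OH stays free) blocks retro-Michael racemisation.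

**Step 4**
Reactants: 8 (2S)-7,4'-bis-O-TBS-6,8-diprenylnaringenin
Product: 9 (2S,2''R)-7,4'-bis-O-TBS-6-(2,3-epoxy-3-methylbutyl)-8-prenylnaringenin
Conditions: Hf(OtBu)4 (10 mol %), N,N'-(trans-cyclohexane-1,2-diyl)bis(N-hydroxy-2,2-diphenylacetamide) (12 mol %; ligand enantiomer required for 2''R), DMPU (20 mol %), 4 Å MS, cumene hydroperoxide (1.2 equiv), PhMe, 0 °C
Reagents that add atoms: cumene hydroperoxide, CC(C)(OO)c1ccccc1
Why: Proposed new method: a site- and enantioselective epoxidation anchored on the peri-hydroxyketone, in which the only free OH of 8 (5-OH, together with C4=O a strong O,O-chelator for Zr/Hf(IV)) exchanges onto the chiral Hf(IV) bis-hydroxamate, and the η2-cumylperoxide on the same metal passes its electrophilic oxygen intramolecularly to the 6-prenyl alkene, which is bishomoallylic to O5 (O5–C5–C6–C1''–C2''=C3''); the 8-prenyl group has no anchor (O7 silylated, O1 an ether) and unbound trisubstituted alkenes are inert to Hf/ROOH at 0 °C, so the C2''–O bond forms only on the C6 chain and the C2-symmetric ligand pocket picks the face that gives 2''R; the silyl group on O7 and the chelation of O5 keep the epoxide from being trapped as a chroman or dihydrofuran; closest known reaction types are Zr/Hf bis-hydroxamic acid epoxidation of homoallylic and bishomoallylic alcohols and V/Ti phenol-directed epoxidation of o-allylphenols.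

**Step 5**
Reactants: 9 (2S,2''R)-7,4'-bis-O-TBS-6-(2,3-epoxy-3-methylbutyl)-8-prenylnaringenin
Product: 10 (2S,2''R)-7,4'-bis-O-TBS-6-(2-hydroxy-3-methylbut-3-enyl)-8-prenylnaringenin
Conditions: Cp2TiCl2 (2.5 equiv), Mn dust, THF, rt; 1 M HCl work-up, 0 °C
Reagents that add atoms: none
Why: Titanocene(III)-mediated homolytic epoxide opening (Nugent–RajanBabu type) breaks the C3''–O bond to the tertiary radical, and a second Cp2TiCl removes a methyl β-hydrogen (mixed disproportionation) to give the isopropenyl carbinol; the C2''–O bond is never touched, so 2''R is retained, and the neutral medium spares C2, the ketone, the silyl ethers and the 8-prenyl group.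

**Step 6**
Reactants: 10 (2S,2''R)-7,4'-bis-O-TBS-6-(2-hydroxy-3-methylbut-3-enyl)-8-prenylnaringenin
Product: 11 target CNP0257325.1
Conditions: KHF2 (4 equiv), MeOH/THF, rt
Reagents that add atoms: none
Why: Fluoride cleavage of the two aryl silyl ethers in a weakly acidic bifluoride buffer avoids the base that would open ring C (loss of 2S and 6/8 scrambling) and the acid that would cyclise the side chains; no stereocentre is touched.

## Compound list

| No. | Name | SMILES | Role |
|---|---|---|---|
| 1 | 2,4,6-trihydroxyacetophenone | CC(=O)c1c(O)cc(O)cc1O | starting material |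
| 2 | prenyl bromide (1-bromo-3-methylbut-2-ene) | CC(C)=CCBr | starting material |
| 3 | 1-[2,4,6-trihydroxy-3,5-bis(3-methylbut-2-enyl)phenyl]ethanone | CC(=O)c1c(O)c(CC=C(C)C)c(O)c(CC=C(C)C)c1O | intermediate |
| 4 | 4-(tert-butyldimethylsilyloxy)benzaldehyde | CC(C)(C)[Si](C)(C)Oc1ccc(C=O)cc1 | starting material |
| 5 | racemic 3-hydroxy-3-[4-(TBSO)phenyl]-1-[2,4,6-trihydroxy-3,5-diprenylphenyl]propan-1-one (aldol adduct, not isolated) | CC(C)=CCc1c(O)c(CC=C(C)C)c(O)c(C(=O)CC(O)c2ccc(O[Si](C)(C)C(C)(C)C)cc2)c1O | intermediate |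
| 6 | (E)-3-[4-(TBSO)phenyl]-1-[2,4,6-trihydroxy-3,5-diprenylphenyl]prop-2-en-1-one | CC(C)=CCc1c(O)c(CC=C(C)C)c(O)c(C(=O)/C=C/c2ccc(O[Si](C)(C)C(C)(C)C)cc2)c1O | intermediate |
| 7 | (2S)-5,7-dihydroxy-6,8-diprenyl-2-[4-(TBSO)phenyl]chroman-4-one (not isolated) | CC(C)=CCc1c(O)c(CC=C(C)C)c2c(c1O)C(=O)C[C@@H](c1ccc(O[Si](C)(C)C(C)(C)C)cc1)O2 | intermediate |
| 8 | (2S)-5-hydroxy-7-(TBSO)-6,8-diprenyl-2-[4-(TBSO)phenyl]chroman-4-one | CC(C)=CCc1c(O[Si](C)(C)C(C)(C)C)c(CC=C(C)C)c2c(c1O)C(=O)C[C@@H](c1ccc(O[Si](C)(C)C(C)(C)C)cc1)O2 | intermediate |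
| 9 | (2S)-6-{[(2R)-3,3-dimethyloxiran-2-yl]methyl}-5-hydroxy-7-(TBSO)-8-prenyl-2-[4-(TBSO)phenyl]chroman-4-one | CC1(C)O[C@@H]1Cc1c(O[Si](C)(C)C(C)(C)C)c(CC=C(C)C)c2c(c1O)C(=O)C[C@@H](c1ccc(O[Si](C)(C)C(C)(C)C)cc1)O2 | intermediate |
| 10 | (2S)-5-hydroxy-6-[(2R)-2-hydroxy-3-methylbut-3-enyl]-7-(TBSO)-8-prenyl-2-[4-(TBSO)phenyl]chroman-4-one | C=C(C)[C@H](O)Cc1c(O[Si](C)(C)C(C)(C)C)c(CC=C(C)C)c2c(c1O)C(=O)C[C@@H](c1ccc(O[Si](C)(C)C(C)(C)C)cc1)O2 | intermediate |
| 11 | (2S)-5,7-dihydroxy-6-[(2R)-2-hydroxy-3-methylbut-3-enyl]-2-(4-hydroxyphenyl)-8-(3-methylbut-2-enyl)chroman-4-one | C=C(C)[C@H](O)Cc1c(O)c(CC=C(C)C)c2c(c1O)C(=O)C[C@@H](c1ccc(O)cc1)O2 | target |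

## Step count and risks

Total step count: 6. Longest linear sequence: 6 (1 → 3 → 6 → 8 → 9 → 10 → 11).

The two stereocentres are set by two independent catalysts. The minor products of steps 3 and 4 are therefore mostly diastereomers of 9 and 10, and chromatography removes them. From step 4 onward base must be avoided, because opening of ring C would now scramble the 6- and 8-side chains.

**Step 4 (the new step).**
- Failure modes:
  - The O4/O5 chelate may hold hafnium too far from the alkene.
  - The bound aryloxide may be oxygenated at C6 to an o-quinol.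
  - O5 may still open the epoxide.
  - The Lewis-acidic alkoxide may epimerise C2.
- Fallback: this uses known chemistry, an ene reaction instead of a directed epoxidation, and sets out from 8. Dye-sensitised photooxygenation (O2, tetraphenylporphyrin, visible light, CH2Cl2, −20 °C, about half conversion) is a Schenck ene reaction. It places OOH on C2'' with shift of the double bond and gives the C2''-epimeric 6-(2-hydroperoxy-3-methylbut-3-enyl)flavanone F1, beside side-chain isomers. PPh3 reduces the crude hydroperoxides. Because C2 is fixed, every isomer is a diastereomer or a constitutional isomer, so preparative HPLC delivers the (2S,2''R) alcohol. The fallback comes back at 10 and skips 9 and step 5. The price is no site or face control, so only about 10–15 % of the mass is useful.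

**Step 3.**
- Failure modes:
  - The acidic 4'-OH of 6 can tie up the amine of the catalyst.
  - A racemic background closure can compete.
  - The closure is reversible, so ee can erode before silylation.
- Fallback: this is kinetic resolution by reduction instead of asymmetric ring closure, and it sets out from 6. Imidazole in DMF at rt closes the ring to the racemic flavanone F2, and TBSCl in the same pot gives the racemic bis-silyl ether F3. Asymmetric transfer hydrogenation follows with [Cp*RhCl((R,R)-TsDPEN)] and HCO2H/Et3N in EtOAc at rt, run to slightly over 50 % conversion. By the usual aryl ketone model this catalyst forms a 4R carbinol, so it is matched with the 2R ketone. It reduces that enantiomer to the cis-(2R,4R)-flavan-4-ol F4, and the prenyl groups are not touched. The unreacted 2S ketone is separated on silica, and the fallback comes back at 8. The yield is capped at 50 %.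

**Step 2.**
- Failure modes:
  - The tetra-anion may be too unreactive.
  - Lithium phenoxides may take over the aryl TBS group.
  - The chalcone may close to racemic flavanone during work-up.
- Fallback: this is a protecting-group route with a classical hydroxide-mediated condensation, and it sets out from 3.
  - MOMCl (2.2 equiv) with iPr2NEt in CH2Cl2 at 0 °C gives the 4,6-bis-MOM ether F5. One chelated OH stays free, and the two ortho-OH groups are equivalent, so there is one product.
  - KOH in EtOH/H2O with commercial 4-(methoxymethoxy)benzaldehyde gives the tris-MOM chalcone F6.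
  - HCl in MeOH at 40 °C gives the free 2',4',6',4-tetrahydroxy-3',5'-diprenylchalcone F7.
  - The catalyst of step 3 closes F7 to (2S)-6,8-diprenylnaringenin F8, which is silylated in the same pot with 2.3 equiv of TBSCl.
  - The fallback comes back at 8 and costs two extra steps.

## Further compounds

F1 | step 4 | (2S)-6-(2-hydroperoxy-3-methylbut-3-enyl)-5-hydroxy-7-(TBSO)-8-prenyl-2-[4-(TBSO)phenyl]chroman-4-one, C2'' epimers | C=C(C)C(OO)Cc1c(O[Si](C)(C)C(C)(C)C)c(CC=C(C)C)c2c(c1O)C(=O)C[C@@H](c1ccc(O[Si](C)(C)C(C)(C)C)cc1)O2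
F2 | step 3 | racemic 5,7-dihydroxy-6,8-diprenyl-2-[4-(TBSO)phenyl]chroman-4-one | CC(C)=CCc1c(O)c(CC=C(C)C)c2c(c1O)C(=O)CC(c1ccc(O[Si](C)(C)C(C)(C)C)cc1)O2
F3 | step 3 | racemic 5-hydroxy-7-(TBSO)-6,8-diprenyl-2-[4-(TBSO)phenyl]chroman-4-one | CC(C)=CCc1c(O[Si](C)(C)C(C)(C)C)c(CC=C(C)C)c2c(c1O)C(=O)CC(c1ccc(O[Si](C)(C)C(C)(C)C)cc1)O2
F4 | step 3 | (2R,4R)-7-(TBSO)-6,8-diprenyl-2-[4-(TBSO)phenyl]chromane-4,5-diol (2,4-cis) | CC(C)=CCc1c(O[Si](C)(C)C(C)(C)C)c(CC=C(C)C)c2c(c1O)[C@H](O)C[C@H](c1ccc(O[Si](C)(C)C(C)(C)C)cc1)O2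
F5 | step 2 | 1-[2-hydroxy-4,6-bis(methoxymethoxy)-3,5-diprenylphenyl]ethanone | CC(=O)c1c(O)c(CC=C(C)C)c(OCOC)c(CC=C(C)C)c1OCOC
F6 | step 2 | (E)-1-[2-hydroxy-4,6-bis(methoxymethoxy)-3,5-diprenylphenyl]-3-[4-(methoxymethoxy)phenyl]prop-2-en-1-one | COCOc1ccc(/C=C/C(=O)c2c(O)c(CC=C(C)C)c(OCOC)c(CC=C(C)C)c2OCOC)cc1
F7 | step 2 | (E)-3-(4-hydroxyphenyl)-1-[2,4,6-trihydroxy-3,5-diprenylphenyl]prop-2-en-1-one | CC(C)=CCc1c(O)c(CC=C(C)C)c(O)c(C(=O)/C=C/c2ccc(O)cc2)c1O
F8 | step 2 | (2S)-5,7-dihydroxy-2-(4-hydroxyphenyl)-6,8-diprenylchroman-4-one | CC(C)=CCc1c(O)c(CC=C(C)C)c2c(c1O)C(=O)C[C@@H](c1ccc(O)cc1)O2
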